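(Readings and results were generated by integration on assumed constants, noise included.)

The pitfall in a dynamic kinetic resolution is to read the excess of right-handed substrate over left-handed substrate as a mark of conversion. A racemate is the zero of that scale. In a quasi-steady state, the reagent's pull on the left hand balances the levelling by the racemization catalyst, so the excess goes as reagent left over live catalyst.

| flask | left-handed substrate | right-handed substrate | reagent | racemization catalyst | remark | time |
|---|---|---|---|---|---|---|
| alpha | 30 mM | 30 mM | 50 mM | 0.20 mM | run made earlier |  |
| cedar | 20 mM | 20 mM | 50.0 mM | 0.20 mM |  | 4.0 h |
| ash | 20 mM | 20 mM | 50.0 mM | 0.20 mM |  | 15 h |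

- alpha (time / min: right-handed substrate / %, left-handed substrate / %, left-handed product / %): 15.0: 29.5, 24.6, 45.0; 30.0: 20.7, 18.8, 60.0; 40.0: 17.3, 14.7, 62.7; 60.0: 14.4, 14.3, 71.5; 80.0: 12.1, 10.0, 72.9

(readings scatter by 1 percentage point)

- which one finishes higher in excess of right-handed substrate over left-handed substrate among what is left of the two ("neither" within 2 percentage points) (cedar / ash / neither)
- excess of right-handed substrate over left-handed substrate among what is left of the two at the end, cedar
- excess of right-handed substrate over left-handed substrate among what is left of the two at the end, ash

- reagent is single-handed; left-handed substrate and right-handed substrate are mirror images of each other, charged as a racemate, each of them at the stated concentration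
- the earlier runs were read with a standard deviation of 1 percentage point
- an excess is the difference of the two amounts in percent of their sum
- an excess is below zero if the other one leads
- the handed part of reagent does not stay in what it makes, so the products of the two hands are mirror images too

My reckoning starts from the alpha run. At 15.0 min its excess reads 9.06%, with about 23.0 mM of reagent left after the left-handed product is counted. Taking the catalyst as charged, excess times live catalyst over reagent left reads 7.88 × 10⁻⁴; call this the balance number. It is a rough reading, since each value carries 1 percentage point of scatter.

Cedar and ash both charge a surplus of 10.0 mM of reagent, so intact catalyst gives 3.94% in each. Now turn the question round: by the balance number, for ash to pass cedar by over 2 points on equal reagent, its live catalyst at 15 h must stand well under cedar's at 4.0 h. The last alpha reading is poor ground for judging this: its excess at 80.0 min reads 9.50% on a sum of just 22.1%, a small difference between two scattered values.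

The forecast gave 4.4% for cedar, 4.2% for ash and neither as the verdict, holding that “the ratio is the same”.

The simulation gives 18.4% for cedar and 25.8% for ash, so the higher one is ash.

    reagent + left-handed substrate → left-handed product (k = 162 M⁻¹ h⁻¹)
    reagent + right-handed substrate → right-handed product (k = 6.07 M⁻¹ h⁻¹)
    left-handed substrate + racemization catalyst ⇌ right-handed substrate + racemization catalyst, rate k3*[racemization catalyst]*[left-handed substrate] forward; the back reaction follows from the equilibrium constant (k = 56900 M⁻¹ h⁻¹)
    racemization catalyst ⇌ dormant form (K = 2.00, k = 0.414 h⁻¹)
    2 racemization catalyst → spent catalyst (k = 1610 M⁻¹ h⁻¹)

The difference in time may be called the main reason for the gap between the two flasks: without it, ash gives 18.4% instead of 25.8%. With ash's live catalyst at 15.0 h, 12.3% of its charge, the balance number gives 31.9% against 25.8%. In the neighbour of cedar charged with 0.80 mM of catalyst, 7.86% stays live and 20.7% of the reagent stays, so the number gives 13.0%; the computed excess is 11.0%.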